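The numbers in the tables come from a simulation with constants of no real substance; noise was put on by code.

Elm's readings lacked 34.2% of its charge at 30.0 h, and I took that as Z. I divided it by the area under elm's E curve, 7.99 h by trapezoids. That gave a first-order constant of 0.0428 /h for E to Z.

Elm's highest [E] read 0.0756 M. Cedar held 0.832 M of E, far more, so I supposed that crystals J hold dissolved [E] near that ceiling.

While J stands, the product 0.003237 M/h is the Z clock, a pseudo-zero-order loss. Integrated, it gives roughly [Z] = rt, an estimate that takes [E] at the ceiling from the start and holds no longer than J stands. Over 2.0 d it takes 0.155 M. If J lasted that long, that would be 7.77% of Friday's charge but 19.4% of Saturday's, a heavier toll on the smaller charge. D pointed the same way: elm read 55.1% at 30.0 h, and cedar read 2.4% at 30.0 h, so the smaller charge had more D. On both counts I ranked the flasks by falling G.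

in all of them: X 100 mM (held)

| run | G | remark | time |
|---|---|---|---|
| elm | 0.19 M | run made earlier |  |
| cedar | 1.6 M | run made earlier |  |
| Friday's | 2.0 M |  | 2.0 d |
| Monday's | 0.50 M |  | 2.0 d |
| Saturday's | 0.80 M |  | 2.0 d |
| Tuesday's | 0.25 M |  | 2.0 d |
| Thursday's | 1.5 M |  | 2.0 d |

| run | time / h | E / % | D / % |
|---|---|---|---|
| elm | 6.00 | 34.8 | 4.7 |
| elm | 15.0 | 39.8 | 26.2 |
| elm | 20.0 | 28.5 | 39.1 |
| elm | 25.0 | 18.0 | 48.4 |
| elm | 30.0 | 10.7 | 55.1 |
| cedar | 3.00 | 6.0 | 0 |
| cedar | 8.00 | 14.8 | 0.3 |
| cedar | 15.0 | 27.7 | 1.0 |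
| cedar | 25.0 | 44.5 | 1.3 |
| cedar | 30.0 | 52.0 | 2.4 |

(readings scatter by 0.3 percentage points)

- amounts and yields of E count J too
- given per volume of solution although it is solid: J
- at the start none of Q is dissolved
- the earlier runs were read with a standard deviation of 0.3 percentage points
- steps thought possible: X <-> Q; G + Q -> E; Q + E -> D; J <-> E; E -> Z

- the flasks put in order of share of E in all that became E or D or Z, best first, at 2.0 d (Friday's / Monday's / Saturday's / Tuesday's / Thursday's)
- the share of E in all that became E or D or Z of the flask you put first, at 2.0 d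
- the share of E in all that became E or D or Z of the flask you put last, at 2.0 d

The forecast gave Friday's > Thursday's > Saturday's > Monday's > Tuesday's, with 86.5% and 2.5%, holding that “crystals cap dissolved E near 0.08 M”. The flasks gave Friday's > Thursday's > Saturday's > Monday's > Tuesday's, with 85.6% and 1.65%.

    X ⇌ Q, rate k1*(csat - [Q]) (kL = 0.390 /h)
    G + Q → E (k = 2.50 /M/h)
    Q + E → D (k = 1.00 /M/h)
    J ⇌ E, rate k4*(cs4 - [E]) while solid is left; crystals form when [E] > cs4 (solubility = 0.0750 M, k = 2.10 /h)
    E → Z (k = 0.0420 /h)

Friday's still held J at 62.5% of its charge at 2.00 d. For Friday's the clock gave 7.77% as Z, and the flask had 8.61%, somewhat more.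

Tuesday's flask read at 20 h still holds J, at 12.5%. There the clock gives 25.9% of the charge as Z, and the computed value is 21.9%.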